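Ring A of the decalin (labdane numbering; C18 = formyl carbon on C4) is disconnected by a retro-Diels–Alder reaction across C2–C3 and C4–C5. The feature exploited is the 1,4-relationship of C18 and the α-oxygen on C6 of ring B: joined as an ester they tether a methacrylate dienophile (C3=C4) to a diene (C2=C1–C10=C5) on an acyclic chain. Heating this (S)-dienyl methacrylate should close ring A and an 18,6-lactone at once and set the quaternary C4 and C5 from C6. Ring B is then closed onto the new C1=C10 olefin by a ketone-terminated cation–olefin cyclisation, and a vinylogous aldol reaction installs the butenolide.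

Key step: step 6

Remark on numbering: decalin carbons are C1–C10, the side chain is C11–C15 (methyl C16 on C13), C17 is the methyl on C8, C18 the 4α-formyl carbon, C19 the 4β-methyl and C20 the 10β-methyl.
Remark on tautomers: the 6α-hydroxy-18-aldehyde unit and its 18,6α-lactol are ring–chain tautomers, and in line with the target structure the open form is written for 17, 18, 21 and 22.

Step 1
Reactants: 1 (2E)-3-methylpent-2-en-4-yn-1-ol
Product: 2 (2E)-3-methylpenta-2,4-dien-1-ol
Conditions: H2 (1 atm), Pd/CaCO3 poisoned with Pb(OAc)2 (Lindlar catalyst), quinoline, EtOAc, rt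
Reagents that add atoms: none
Why: Lindlar semihydrogenation of the terminal alkyne should stop at the vinyl group and leave the (E)-trisubstituted olefin untouched.

Step 2
Reactants: 2 (2E)-3-methylpenta-2,4-dien-1-ol
Product: 3 (2E)-3-methylpenta-2,4-dienal
Conditions: MnO2, CH2Cl2, rt (solution used directly)
Reagents that add atoms: none
Why: MnO2 oxidation of an allylic alcohol is selective and non-isomerising, so the (E)-dienal should form without over-oxidation.

Step 3
Reactants: 3 (2E)-3-methylpenta-2,4-dienal, 4 allenylboronic acid pinacol ester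
Product: 6 (4S,5E)-6-methylocta-5,7-dien-1-yn-4-ol, via pinacol borate ester 5 (not isolated)
Conditions: (S)-TRIP phosphoric acid (5 mol%), 4 Å molecular sieves, toluene, 0 °C; aq. NaHCO3 work-up
Reagents that add atoms: allenylboronic acid pinacol ester 4 (C=C=CB1OC(C)(C)C(C)(C)O1)
Why: Chiral phosphoric acid-catalysed carbonyl propargylation (SE2' transfer from the allenylboronate through a six-membered transition state) should deliver the propargyl group to the Si face of the enal and set the (S)-carbinol, the future C6, the borate being hydrolysed on work-up.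

Step 4
Reactants: 6 (4S,5E)-6-methylocta-5,7-dien-1-yn-4-ol, 7 methyl vinyl ketone
Product: 9 (5E,8S,9E)-8-hydroxy-6,10-dimethyldodeca-5,9,11-trien-2-one, via alkenyl(dimethyl)alane 8 (not isolated)
Conditions: Me3Al, Cp2ZrCl2 (20 mol%), CH2Cl2, 0 °C to rt; then Cu(O2CC4H3S) (copper thiophene-2-carboxylate, 10 mol%), 7 (excess), Et2O/THF, −30 °C; aq. KNaC4H4O6
Reagents that add atoms: trimethylaluminium (C[Al](C)C); methyl vinyl ketone 7 (CC(=O)C=C)
Why: Negishi zirconium-catalysed methylalumination adds methyl and aluminium syn across the terminal alkyne (methyl at the internal carbon), which fixes the (E)-olefin C8=C9 with C17, and copper-catalysed conjugate addition of the alkenylalane to the enone then attaches C11–C13 with retention of geometry.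

Step 5
Reactants: 9 (5E,8S,9E)-8-hydroxy-6,10-dimethyldodeca-5,9,11-trien-2-one, 10 methacryloyl chloride
Product: 11 (3E,5S,7E)-3,7-dimethyl-11-oxododeca-1,3,7-trien-5-yl 2-methylprop-2-enoate
Conditions: Et3N, DMAP (cat.), CH2Cl2, 0 °C
Reagents that add atoms: methacryloyl chloride 10 (CC(=C)C(Cl)=O)
Why: DMAP-catalysed acylation under basic conditions should esterify the secondary dienylic alcohol without ionising its allylic C–O bond, so the C6 configuration is kept.

Step 6
Reactants: 11 (3E,5S,7E)-3,7-dimethyl-11-oxododeca-1,3,7-trien-5-yl 2-methylprop-2-enoate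
Product: 12 (3S,3aR,7aR)-4,7a-dimethyl-3-[(2E)-2-methyl-6-oxohept-2-en-1-yl]-3a,6,7,7a-tetrahydro-2-benzofuran-1(3H)-one (trans-fused 18,6-lactone on ring A with C1=C10)
Conditions: 1,2-dichlorobenzene (0.01 M), BHT, 160 °C, sealed vessel
Reagents that add atoms: none
Why: Concerted thermal [4+2] cycloaddition in which the methacrylate C3=C4 adds across the termini C2 and C5 of the diene C2=C1–C10=C5, forming C2–C3 and C4–C5 and leaving C1=C10. The closest known reaction type is the intramolecular Diels–Alder reaction of pentadienyl acrylates (ester-linked 1,3,8-nonatrienes), including those with a substituent on the diene carbon next to the tether. Ring A is closed as the cyclohexene of the cycloaddition by both new bonds, and the γ-lactone (C18–O–C6) is closed as the tether ring by the fusion bond C4–C5. C5 is controlled by C6: allylic 1,3-strain with the C10 methyl (C20) holds H6 in the diene plane, so the dienophile can only add to the face that carries the ester oxygen, with the C7 chain pointing away. The quaternary C4 is set by the exo orientation of the tether carbonyl (C19 methyl endo), which gives the trans-fused lactone with C18 α and C19 β. The step needs trans over cis ring fusion and bonding of C4 to C5 against the directing effect of the C10 methyl; the short tether enforces the regiochemistry, and the C10 methyl next to the tether together with the α-methyl of the dienophile should favour the exo-carbonyl mode.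

Step 7
Reactants: 12 trans-fused lactone
Product: 14 8α-hydroxy-13-oxo-14,15-dinorlabdan-18,6α-olide (4β-methyl, 5α-H, 9α-H, 10β-methyl), via cyclic enol ether 13 (not isolated)
Conditions: ClSO3H (excess, proton source, not consumed), 2-nitropropane, −78 °C; then H2O/THF, rt
Reagents that add atoms: water (O)
Why: Proton-initiated cation–olefin cyclisation of the farnesylacetone type, in which Markovnikov protonation of C1=C10 gives the tertiary C10 cation, the (E)-C8=C9 olefin attacks its α face through a chair (the β face is screened by the axial C19 methyl) and the ketone oxygen captures C8 anti, so that the trans-decalin with 10β-methyl, 9β-side chain and 8α-oxygen should result, the cyclic enol ether then being hydrolysed by the dilute acid of the quench.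

Step 8
Reactants: 14 8α-hydroxy-13-oxo-14,15-dinorlabdan-18,6α-olide, 15 triethyl phosphonoacetate
Product: 16 (13E)-15-ethoxy-8α-hydroxy-15-oxolabd-13-en-18,6α-olide
Conditions: NaH, THF, 0 °C to reflux
Reagents that add atoms: triethyl phosphonoacetate 15 (CCOC(=O)CP(=O)(OCC)OCC)
Why: Horner–Wadsworth–Emmons olefination of the methyl ketone should give mainly the (E)-enoate (C13=C14), the minor (Z)-isomer being removed by chromatography, while the lactone has no α-hydrogen and the tertiary alkoxide is inert.

Step 9
Reactants: 16 (13E)-15-ethoxy-8α-hydroxy-15-oxolabd-13-en-18,6α-olide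
Product: 17 (13E)-6α,8α,15-trihydroxylabd-13-en-18-al
Conditions: iBu2AlH (DIBAL-H, excess), CH2Cl2, −78 °C; aq. KNaC4H4O6
Reagents that add atoms: none
Why: DIBAL-H reduction should take the enoate to the allylic alcohol and stop at the lactol stage for the hindered lactone, because the cyclic aluminium hemiacetal is stable at −78 °C.

Step 10
Reactants: 17 (13E)-6α,8α,15-trihydroxylabd-13-en-18-al
Product: 18 (13E)-6α,8α-dihydroxylabd-13-ene-15,18-dial
Conditions: MnO2, CH2Cl2, rt
Reagents that add atoms: none
Why: MnO2 should oxidise only the primary allylic alcohol and leave the secondary and tertiary alcohols and the neopentyl aldehyde untouched.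

Step 11
Reactants: 19 4-methylfuran-2(5H)-one
Product: 20 4-methyl-2-(trimethylsilyloxy)furan
Conditions: TMSOTf, Et3N, Et2O, 0 °C (used without purification)
Reagents that add atoms: trimethylsilyl triflate (C[Si](C)(C)OS(=O)(=O)C(F)(F)F)
Why: Soft enolisation and O-silylation of the butenolide gives the 2-silyloxyfuran needed as the nucleophile of the vinylogous Mukaiyama aldol reaction.

Step 12
Reactants: 18 (13E)-6α,8α-dihydroxylabd-13-ene-15,18-dial, 20 4-methyl-2-(trimethylsilyloxy)furan
Product: 22 target CNP0112578.1, via trimethylsilyl ether 21 (not isolated)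
Conditions: Ti(OiPr)4/(R)-BINOL (20 mol%), Et2O, −20 °C; then 1 M HCl, THF, 0 °C
Reagents that add atoms: 4-methyl-2-(trimethylsilyloxy)furan 20 (Cc1coc(O[Si](C)(C)C)c1)
Why: Catalytic asymmetric vinylogous Mukaiyama aldol reaction in which the silyloxyfuran should attack through its C5 at the unhindered enal and not at the neopentyl C18 aldehyde, the (R)-BINOL–titanium complex is expected to direct attack to the Re face (15S) as in related titanium–BINOL carbonyl additions, the usual syn (threo) preference of Lewis-acid-mediated silyloxyfuran additions sets the (S)-γ-carbon of the butenolide, and the acid work-up cleaves the silyl ether.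

Compound list
1 | (2E)-3-methylpent-2-en-4-yn-1-ol | C#C/C(C)=C/CO | starting material
2 | (2E)-3-methylpenta-2,4-dien-1-ol | C=C/C(C)=C/CO | intermediate
3 | (2E)-3-methylpenta-2,4-dienal | C=C/C(C)=C/C=O | intermediate
4 | allenylboronic acid pinacol ester | C=C=CB1OC(C)(C)C(C)(C)O1 | starting material
5 | pinacol borate ester of 6 | C#CC[C@H](OB1OC(C)(C)C(C)(C)O1)/C=C(\C)C=C | intermediate
6 | (4S,5E)-6-methylocta-5,7-dien-1-yn-4-ol | C#CC[C@H](O)/C=C(\C)C=C | intermediate
7 | methyl vinyl ketone | CC(=O)C=C | starting material
8 | (E)-alkenyl(dimethyl)alane, O-dimethylaluminium alkoxide, from methylalumination of 6 | C[Al](C)/C=C(\C)C[C@H](O[Al](C)C)/C=C(\C)C=C | intermediate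
9 | (5E,8S,9E)-8-hydroxy-6,10-dimethyldodeca-5,9,11-trien-2-one | CC(=O)CC/C=C(\C)C[C@H](O)/C=C(\C)C=C | intermediate
10 | methacryloyl chloride | CC(=C)C(Cl)=O | starting material
11 | (3E,5S,7E)-3,7-dimethyl-11-oxododeca-1,3,7-trien-5-yl 2-methylprop-2-enoate | CC(=O)CC/C=C(\C)C[C@H](OC(=O)C(C)=C)/C=C(\C)C=C | intermediate
12 | (3S,3aR,7aR)-4,7a-dimethyl-3-[(2E)-2-methyl-6-oxohept-2-en-1-yl]-3a,6,7,7a-tetrahydro-2-benzofuran-1(3H)-one | CC(=O)CC/C=C(\C)C[C@@H]1OC(=O)[C@]2(C)CCC=C(C)[C@@H]12 | intermediate
13 | 8α,13-epoxy-14,15-dinorlabd-12-en-18,6α-olide | CC1=CC[C@@H]2[C@@]3(C)CCC[C@@]4(C)C(=O)O[C@H]([C@H]34)C[C@@]2(C)O1 | intermediate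
14 | 8α-hydroxy-13-oxo-14,15-dinorlabdan-18,6α-olide | CC(=O)CC[C@@H]1[C@@]2(C)CCC[C@@]3(C)C(=O)O[C@H]([C@H]23)C[C@@]1(C)O | intermediate
15 | triethyl phosphonoacetate | CCOC(=O)CP(=O)(OCC)OCC | starting material
16 | (13E)-15-ethoxy-8α-hydroxy-15-oxolabd-13-en-18,6α-olide | CCOC(=O)/C=C(\C)CC[C@@H]1[C@@]2(C)CCC[C@@]3(C)C(=O)O[C@H]([C@H]23)C[C@@]1(C)O | intermediate
17 | (13E)-6α,8α,15-trihydroxylabd-13-en-18-al | OC/C=C(\C)CC[C@@H]1[C@@]2(C)CCC[C@@](C)(C=O)[C@@H]2[C@@H](O)C[C@@]1(C)O | intermediate
18 | (13E)-6α,8α-dihydroxylabd-13-ene-15,18-dial | O=C/C=C(\C)CC[C@@H]1[C@@]2(C)CCC[C@@](C)(C=O)[C@@H]2[C@@H](O)C[C@@]1(C)O | intermediate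
19 | 4-methylfuran-2(5H)-one | CC1=CC(=O)OC1 | starting material
20 | 4-methyl-2-(trimethylsilyloxy)furan | Cc1coc(O[Si](C)(C)C)c1 | intermediate
21 | 15-O-trimethylsilyl ether of 22 | CC1=CC(=O)O[C@@H]1[C@@H](O[Si](C)(C)C)/C=C(\C)CC[C@@H]1[C@@]2(C)CCC[C@@](C)(C=O)[C@@H]2[C@@H](O)C[C@@]1(C)O | intermediate
22 | CNP0112578.1, (5S)-5-[(1S,2E)-1-hydroxy-3-methyl-5-(4α-formyl-6α,8α-dihydroxy-4β,8β,10β-trimethyl-trans-decalin-9β-yl)pent-2-en-1-yl]-4-methylfuran-2(5H)-one | CC1=CC(=O)O[C@@H]1[C@@H](O)/C=C(\C)CC[C@@H]1[C@@]2(C)CCC[C@@](C)(C=O)[C@@H]2[C@@H](O)C[C@@]1(C)O | target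

Total step count: 12. Longest linear sequence: 11 steps (steps 1–10 and 12; step 11 is a one-step branch).

Steps most likely to fail

Step 6. The cycloaddition may pass through the endo-carbonyl transition state and give the cis-fused lactone, which means the wrong configuration at the quaternary C4. It may also be outrun by ester elimination or polymerisation at the temperature the unactivated methacrylate needs. The fallback places a removable, activating and endo-directing ester on C3. It sets out from 9: esterification with (2E)-4-methoxy-2-methyl-4-oxobut-2-enoic acid (EDC·HCl, DMAP) gives the mesaconate triene F1. Its intramolecular Diels–Alder reaction (toluene, 110 °C) is expected to put the terminal ester endo and so the tether carbonyl exo, giving the trans-fused lactone ester F2. LiOH followed by acidification gives the acid F3. This is converted into the Barton ester F4 (N-hydroxypyridine-2-thione, DCC) and reduced with t-BuSH under visible light (Barton decarboxylation), which comes back to the route at 12.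

Step 7. Protonation may be unselective: a C8 cation may be captured by the ketone oxygen before the C9–C10 bond forms, the C10 cation may lose a proton toward C5 and erode the C5 configuration, or closure may occur on the β face to a cis-decalin. The fallback replaces proton initiation by electrophilic mercuration under non-acidic conditions. It sets out from 12: Hg(OTf)2·PhNMe2 (MeNO2, −20 °C; then aq. NaCl) should give the cyclised 1β-chloromercurial enol ether F5. Reductive demercuration (NaBH4, aq. NaOH, THF, 0 °C) comes back to the route at 13, which is hydrolysed to 14 as in the second operation of step 7.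

Step 12. The hindered C18 aldehyde and the free hydroxyls may compete for the silyloxyfuran and bind the titanium catalyst, which would lower both chemoselectivity and catalyst-controlled facial selectivity at the remote enal. The fallback masks the C18 aldehyde before the enal is made. It sets out from 17: MeOH with PPTS gives the cyclic methyl acetal F6, MnO2 gives the enal acetal F7, and the same vinylogous aldol reaction with 20 gives the silyl ether acetal F8. Aqueous acetic acid in THF then cleaves the silyl ether and the acetal and comes back to the route at 22.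

Further compounds
F1 | step 6 | 4-methyl 1-[(3E,5S,7E)-3,7-dimethyl-11-oxododeca-1,3,7-trien-5-yl] (2E)-2-methylbut-2-enedioate (mesaconate triene) | CC(=O)CC/C=C(\C)C[C@H](OC(=O)/C(C)=C/C(=O)OC)/C=C(\C)C=C
F2 | step 6 | 3β-methoxycarbonyl derivative of lactone 12 (trans-fused) | CC(=O)CC/C=C(\C)C[C@@H]1OC(=O)[C@]2(C)[C@@H](C(=O)OC)CC=C(C)[C@@H]12
F3 | step 6 | 3β-carboxylic acid derivative of lactone 12 | CC(=O)CC/C=C(\C)C[C@@H]1OC(=O)[C@]2(C)[C@@H](C(=O)O)CC=C(C)[C@@H]12
F4 | step 6 | Barton ester (2-thioxopyridin-1(2H)-yl ester) of F3 | CC(=O)CC/C=C(\C)C[C@@H]1OC(=O)[C@]2(C)[C@@H](C(=O)ON3C=CC=CC3=S)CC=C(C)[C@@H]12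
F5 | step 7 | 1β-chloromercurio-8α,13-epoxy-14,15-dinorlabd-12-en-18,6α-olide | CC1=CC[C@@H]2[C@@]3(C)[C@H]([Hg]Cl)CC[C@@]4(C)C(=O)O[C@H]([C@H]34)C[C@@]2(C)O1
F6 | step 12 | (13E)-18-methoxy-18,6α-epoxylabd-13-ene-8α,15-diol (methyl acetal of 17) | OC/C=C(\C)CC[C@@H]1[C@@]2(C)CCC[C@@]3(C)C(OC)O[C@H]([C@H]23)C[C@@]1(C)O
F7 | step 12 | (13E)-8α-hydroxy-18-methoxy-18,6α-epoxylabd-13-en-15-al | O=C/C=C(\C)CC[C@@H]1[C@@]2(C)CCC[C@@]3(C)C(OC)O[C@H]([C@H]23)C[C@@]1(C)O
F8 | step 12 | 15-O-trimethylsilyl ether, 18-methyl acetal of 22 | CC1=CC(=O)O[C@@H]1[C@@H](O[Si](C)(C)C)/C=C(\C)CC[C@@H]1[C@@]2(C)CCC[C@@]3(C)C(OC)O[C@H]([C@H]23)C[C@@]1(C)O
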